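**Retrosynthetic overview**
1. Target ⇐ chelation-controlled reduction of the (S)-α-aryloxy ketone ⇐ Mitsunobu etherification (inversion) of the all-cis oxolane phenol with an (R)-lactate-derived α-hydroxy ketone.
2. Phenol ⇐ hydrogenolysis of a p-xylylene-linked bis(oxolane), so two cores are built on one molecule.
3. Each oxolane ⇐ aryllithium addition to an all-cis γ-lactone, then silane reduction of the cyclic oxocarbenium ion (hydride opposite the three cis substituents).
4. Ring formation: the two γ-lactone rings close together in one twofold asymmetric transfer hydrogenation/lactonization of a bis(γ-keto acid); these rings become the two oxolanes, and no other ring is made.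
5. Bis(keto acid) ⇐ twofold Rh-catalysed enantioselective arylzinc opening of meso-2,3-dimethylsuccinic anhydride (from dimethylmaleic anhydride) by the dibromide made from 4-bromoguaiacol and 1,4-bis(bromomethyl)benzene.

The ligand t-Bu-PHOX is used as whichever enantiomer gives the (2S,3R) keto-acid arms in step 3; a trial coupling shows the sense of induction.

**Step 1**
Reactants: 1 4-bromo-2-methoxyphenol (2 equiv); 2 1,4-bis(bromomethyl)benzene
Product: 3 1,4-bis[(4-bromo-2-methoxyphenoxy)methyl]benzene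
Conditions: K2CO3, DMF, 60 °C
Reagents that add atoms: none
Why: Twofold Williamson etherification gives a robust bis(benzylic aryl ether) that protects both phenols, lets each later operation build two cores at once, and is removed by hydrogenolysis; no stereocentre is involved.

**Step 2**
Reactants: 4 2,3-dimethylmaleic anhydride
Product: 5 meso-2,3-dimethylsuccinic anhydride [(3R,4S)-3,4-dimethyloxolane-2,5-dione; methyls cis]
Conditions: H2 (4 atm), Pd/C, EtOAc, rt
Reagents that add atoms: none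
Why: Heterogeneous catalytic hydrogenation adds H2 syn across the tetrasubstituted alkene, so the two methyl-bearing centres are created as the cis (meso) pair only.

**Step 3**
Reactants: 3; 5 (2.4 equiv)
Product: 8 4,4'-{1,4-phenylenebis[methyleneoxy(3-methoxy-4,1-phenylene)]}bis[(2S,3R)-2,3-dimethyl-4-oxobutanoic acid], via bis(aryllithium) 6 (not isolated), via bis(arylzinc triflate) 7 (not isolated)
Conditions: n-BuLi (2.1 equiv), THF, −78 °C; Zn(OTf)2 (2.2 equiv), −78 °C → rt; then 5, [Rh(cod)Cl]2 (5 mol %), t-Bu-PHOX (10 mol %, the one antipode that delivers 8), THF–DMF, 50 °C; 1 M HCl work-up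
Reagents that add atoms: none
Why: After Br/Li exchange and transmetalation, the Rh/phosphinooxazoline-catalysed enantioselective cross-coupling of an arylzinc with a meso anhydride (desymmetrization) opens one enantiotopic acyl C–O bond on each arm, which turns the meso methyl pair into the (2S,3R) keto acid without touching either methyl centre.

**Step 4**
Reactants: 8
Product: 10 5,5'-{1,4-phenylenebis[methyleneoxy(3-methoxy-4,1-phenylene)]}bis[(3S,4R,5S)-3,4-dimethyloxolan-2-one] (each lactone all-cis), via bis(hydroxy acid) 9 (not isolated)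
Conditions: RuCl[(S,S)-TsDPEN](p-cymene) (4 mol %), HCO2H–Et3N (5:2), DMF, 40 °C; then TsOH·H2O (cat.), PhMe, 60 °C
Reagents that add atoms: none
Why: Noyori-type asymmetric transfer hydrogenation sets both benzylic carbinols (S) by catalyst control, independent of the Felkin preference, and both γ-hydroxy acids lactonize in the same operation, so two all-cis γ-lactone rings close at once; arms of the minor configuration end up as trans-lactone diastereomers and are removed by crystallization.

**Step 5**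
Reactants: 10; 11 4-bromo-1,2-dimethoxybenzene (2.6 equiv)
Product: 14 1,4-bis({4-[(2S,3R,4S,5R)-5-(3,4-dimethoxyphenyl)-3,4-dimethyloxolan-2-yl]-2-methoxyphenoxy}methyl)benzene, via 3,4-dimethoxyphenyllithium 12 (not isolated), via bis(lactol) 13 (not isolated)
Conditions: 11, n-BuLi, THF, −78 °C; add 10, −78 °C; aq NH4Cl, crude taken on; Et3SiH (8 equiv), BF3·OEt2 (4 equiv), CH2Cl2, −78 °C
Reagents that add atoms: none
Why: Aryllithium addition to each lactone carbonyl gives the lactol, and BF3-promoted ionization with silane reduction (ionic hydrogenation of a cyclic oxocarbenium ion) delivers hydride to the face opposite the three cis substituents, which sets the new benzylic centre (5R) and gives the all-cis oxolane on each arm.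

**Step 6**
Reactants: 14
Product: 15 4-[(2S,3R,4S,5R)-5-(3,4-dimethoxyphenyl)-3,4-dimethyloxolan-2-yl]-2-methoxyphenol (2 equiv per 14)
Conditions: H2 (1 atm), Pd/C, EtOAc–EtOH, rt
Reagents that add atoms: none
Why: Hydrogenolysis of the two benzyl aryl ethers is much faster than cleavage of the ring dialkyl benzylic C–O bonds, so two molecules of phenol are released with all four stereocentres unchanged.

**Step 7**
Reactants: 16 methyl (R)-lactate
Product: 17 (R)-2-hydroxy-1-(pyrrolidin-1-yl)propan-1-one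
Conditions: pyrrolidine (3 equiv), neat, rt
Reagents that add atoms: pyrrolidine C1CCNC1
Why: Ester aminolysis by a secondary amine under neutral conditions does not enolize the lactate centre, so the (R) configuration is kept.

**Step 8**
Reactants: 17; 18 3,4-dimethoxyphenylmagnesium bromide (2.5 equiv)
Product: 19 (R)-1-(3,4-dimethoxyphenyl)-2-hydroxypropan-1-one
Conditions: THF, −20 → 0 °C; aq NH4Cl
Reagents that add atoms: none
Why: Grignard acylation with a tertiary amide: the first equivalent forms the magnesium alkoxide, the second adds once to give a chelated tetrahedral adduct that collapses to the ketone only on work-up, so there is no over-addition and the α-centre stays (R).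

**Step 9**
Reactants: 15; 19
Product: 20 (2S)-1-(3,4-dimethoxyphenyl)-2-{4-[(2S,3R,4S,5R)-5-(3,4-dimethoxyphenyl)-3,4-dimethyloxolan-2-yl]-2-methoxyphenoxy}propan-1-one
Conditions: PPh3, DIAD, THF, 0 °C → rt
Reagents that add atoms: none
Why: Mitsunobu etherification: the phenoxide displaces the oxyphosphonium group by SN2 under non-basic conditions, which inverts the carbinol carbon from (R) to the (S) aryloxy centre of the target.

**Step 10**
Reactants: 20
Product: 21 (1R,2S)-1-(3,4-dimethoxyphenyl)-2-{4-[(2S,3R,4S,5R)-5-(3,4-dimethoxyphenyl)-3,4-dimethyloxolan-2-yl]-2-methoxyphenoxy}propan-1-ol (CNP0286615.2)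
Conditions: Zn(BH4)2, Et2O, −30 °C
Reagents that add atoms: none
Why: Chelation-controlled (Cram-chelate) hydride reduction: zinc bridges the carbonyl and aryloxy oxygens and hydride adds from the face of the small H substituent, which gives the erythro (1R,2S) alcohol.

**Compound list**
1 | 4-bromo-2-methoxyphenol | COc1cc(Br)ccc1O | starting material
2 | 1,4-bis(bromomethyl)benzene | BrCc1ccc(CBr)cc1 | starting material
3 | 1,4-bis[(4-bromo-2-methoxyphenoxy)methyl]benzene | COc1cc(Br)ccc1OCc1ccc(COc2ccc(Br)cc2OC)cc1 | intermediate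
4 | 2,3-dimethylmaleic anhydride | CC1=C(C)C(=O)OC1=O | starting material
5 | meso-2,3-dimethylsuccinic anhydride, (3R,4S)-3,4-dimethyloxolane-2,5-dione | O=C1[C@@H](C)[C@@H](C)C(=O)O1 | intermediate
6 | bis(aryllithium), 1,4-bis[(4-lithio-2-methoxyphenoxy)methyl]benzene | [Li]c1ccc(OCc2ccc(COc3ccc([Li])cc3OC)cc2)c(OC)c1 | intermediate
7 | bis(arylzinc triflate) of 3 | FC(F)(F)S(=O)(=O)O[Zn]c1ccc(OCc2ccc(COc3ccc([Zn]OS(=O)(=O)C(F)(F)F)cc3OC)cc2)c(OC)c1 | intermediate
8 | 4,4'-{1,4-phenylenebis[methyleneoxy(3-methoxy-4,1-phenylene)]}bis[(2S,3R)-2,3-dimethyl-4-oxobutanoic acid] | OC(=O)[C@@H](C)[C@@H](C)C(=O)c1ccc(OCc2ccc(COc3ccc(C(=O)[C@H](C)[C@H](C)C(=O)O)cc3OC)cc2)c(OC)c1 | intermediate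
9 | 4,4'-{1,4-phenylenebis[methyleneoxy(3-methoxy-4,1-phenylene)]}bis[(2S,3R,4S)-4-hydroxy-2,3-dimethylbutanoic acid] | OC(=O)[C@@H](C)[C@@H](C)[C@H](O)c1ccc(OCc2ccc(COc3ccc([C@@H](O)[C@H](C)[C@H](C)C(=O)O)cc3OC)cc2)c(OC)c1 | intermediate
10 | 5,5'-{1,4-phenylenebis[methyleneoxy(3-methoxy-4,1-phenylene)]}bis[(3S,4R,5S)-3,4-dimethyloxolan-2-one] | COc1cc([C@H]2OC(=O)[C@@H](C)[C@H]2C)ccc1OCc1ccc(COc2ccc([C@H]3OC(=O)[C@@H](C)[C@H]3C)cc2OC)cc1 | intermediate
11 | 4-bromo-1,2-dimethoxybenzene | COc1ccc(Br)cc1OC | starting material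
12 | 3,4-dimethoxyphenyllithium | [Li]c1ccc(OC)c(OC)c1 | intermediate
13 | bis(lactol): each arm (3S,4R,5S)-2-(3,4-dimethoxyphenyl)-2-hydroxy-3,4-dimethyloxolan-5-yl, anomeric mixture | COc1cc([C@H]2OC(O)(c3ccc(OC)c(OC)c3)[C@@H](C)[C@H]2C)ccc1OCc1ccc(COc2ccc([C@H]3OC(O)(c4ccc(OC)c(OC)c4)[C@@H](C)[C@H]3C)cc2OC)cc1 | intermediate
14 | 1,4-bis({4-[(2S,3R,4S,5R)-5-(3,4-dimethoxyphenyl)-3,4-dimethyloxolan-2-yl]-2-methoxyphenoxy}methyl)benzene | COc1cc([C@H]2O[C@@H](c3ccc(OC)c(OC)c3)[C@@H](C)[C@H]2C)ccc1OCc1ccc(COc2ccc([C@H]3O[C@@H](c4ccc(OC)c(OC)c4)[C@@H](C)[C@H]3C)cc2OC)cc1 | intermediate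
15 | 4-[(2S,3R,4S,5R)-5-(3,4-dimethoxyphenyl)-3,4-dimethyloxolan-2-yl]-2-methoxyphenol | COc1cc([C@H]2O[C@@H](c3ccc(OC)c(OC)c3)[C@@H](C)[C@H]2C)ccc1O | intermediate
16 | methyl (R)-lactate | C[C@@H](O)C(=O)OC | starting material
17 | (R)-2-hydroxy-1-(pyrrolidin-1-yl)propan-1-one | C[C@@H](O)C(=O)N1CCCC1 | intermediate
18 | 3,4-dimethoxyphenylmagnesium bromide (THF solution) | COc1ccc([Mg]Br)cc1OC | starting material
19 | (R)-1-(3,4-dimethoxyphenyl)-2-hydroxypropan-1-one | C[C@@H](O)C(=O)c1ccc(OC)c(OC)c1 | intermediate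
20 | (2S)-1-(3,4-dimethoxyphenyl)-2-{4-[(2S,3R,4S,5R)-5-(3,4-dimethoxyphenyl)-3,4-dimethyloxolan-2-yl]-2-methoxyphenoxy}propan-1-one | COc1ccc(C(=O)[C@H](C)Oc2ccc([C@H]3O[C@@H](c4ccc(OC)c(OC)c4)[C@@H](C)[C@H]3C)cc2OC)cc1OC | intermediate
21 | (1R,2S)-1-(3,4-dimethoxyphenyl)-2-{4-[(2S,3R,4S,5R)-5-(3,4-dimethoxyphenyl)-3,4-dimethyloxolan-2-yl]-2-methoxyphenoxy}propan-1-ol | COc1ccc([C@@H](O)[C@H](C)Oc2ccc([C@H]3O[C@@H](c4ccc(OC)c(OC)c4)[C@@H](C)[C@H]3C)cc2OC)cc1OC | target

**Step count and risks**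
Total steps: 10. Longest linear sequence: 7 (steps 2, 3, 4, 5, 6, 9, 10; equally 1, 3, 4, 5, 6, 9, 10).

Most likely to fail, first: step 3. Both arms of a bis(arylzinc) must couple, and the sense and level of induction are untested on this nucleophile. The fallback sets out from 5 (with 3) and returns at 10. Cinchona-alkaloid-mediated benzyl alcoholysis of 5 (quinidine, BnOH, PhMe, −55 °C; quinine if the mirror-image product forms) gives the half-ester (2R,3S)-4-(benzyloxy)-2,3-dimethyl-4-oxobutanoic acid F1. Oxalyl chloride with catalytic DMF turns it into the acyl chloride benzyl (2S,3R)-4-chloro-2,3-dimethyl-4-oxobutanoate F2. The bis(arylzinc) 7, made from 3 as in step 3, is acylated on both arms with F2 under Pd(PPh3)4 (Negishi acylation) to the bis(keto benzyl ester) F3. Under the step-4 transfer hydrogenation F3 gives the bis(hydroxy benzyl ester) F4, which closes to 10 with TsOH in warm toluene.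

Second: step 4. The catalyst must override the substrate's Felkin bias on an α-branched, electron-rich aryl ketone that may also reduce slowly. The fallback sets out from 8 and returns at 10. Me3SiCHN2 (PhMe–MeOH) gives the bis(keto methyl ester) F5. The (R)-Me-CBS oxazaborolidine with BH3·SMe2 (THF, −20 °C) reduces both ketones to the bis(hydroxy methyl ester) F6 with (4S) carbinols. TsOH in toluene then closes both lactones to 10.

Third: step 9. The activated α-hydroxy ketone may eliminate or partly racemize under Mitsunobu conditions. The fallback sets out from 19 (with 15) and returns at 20. TsCl, Et3N and DMAP give the sulfonate (R)-1-(3,4-dimethoxyphenyl)-1-oxopropan-2-yl 4-methylbenzenesulfonate F7. Phenol 15 displaces it with the phosphazene base BEMP in MeCN at rt (SN2, inversion) to give 20.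

**Further compounds**
F1 | step 3 | (2R,3S)-4-(benzyloxy)-2,3-dimethyl-4-oxobutanoic acid | O=C(OCc1ccccc1)[C@@H](C)[C@@H](C)C(=O)O
F2 | step 3 | benzyl (2S,3R)-4-chloro-2,3-dimethyl-4-oxobutanoate | O=C(OCc1ccccc1)[C@@H](C)[C@@H](C)C(=O)Cl
F3 | step 3 | dibenzyl 4,4'-{1,4-phenylenebis[methyleneoxy(3-methoxy-4,1-phenylene)]}bis[(2S,3R)-2,3-dimethyl-4-oxobutanoate] | O=C(OCc1ccccc1)[C@@H](C)[C@@H](C)C(=O)c1ccc(OCc2ccc(COc3ccc(C(=O)[C@H](C)[C@H](C)C(=O)OCc4ccccc4)cc3OC)cc2)c(OC)c1
F4 | step 3 | dibenzyl 4,4'-{1,4-phenylenebis[methyleneoxy(3-methoxy-4,1-phenylene)]}bis[(2S,3R,4S)-4-hydroxy-2,3-dimethylbutanoate] | O=C(OCc1ccccc1)[C@@H](C)[C@@H](C)[C@H](O)c1ccc(OCc2ccc(COc3ccc([C@@H](O)[C@H](C)[C@H](C)C(=O)OCc4ccccc4)cc3OC)cc2)c(OC)c1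
F5 | step 4 | dimethyl 4,4'-{1,4-phenylenebis[methyleneoxy(3-methoxy-4,1-phenylene)]}bis[(2S,3R)-2,3-dimethyl-4-oxobutanoate] | COC(=O)[C@@H](C)[C@@H](C)C(=O)c1ccc(OCc2ccc(COc3ccc(C(=O)[C@H](C)[C@H](C)C(=O)OC)cc3OC)cc2)c(OC)c1
F6 | step 4 | dimethyl 4,4'-{1,4-phenylenebis[methyleneoxy(3-methoxy-4,1-phenylene)]}bis[(2S,3R,4S)-4-hydroxy-2,3-dimethylbutanoate] | COC(=O)[C@@H](C)[C@@H](C)[C@H](O)c1ccc(OCc2ccc(COc3ccc([C@@H](O)[C@H](C)[C@H](C)C(=O)OC)cc3OC)cc2)c(OC)c1
F7 | step 9 | (R)-1-(3,4-dimethoxyphenyl)-1-oxopropan-2-yl 4-methylbenzenesulfonate | C[C@@H](OS(=O)(=O)c1ccc(C)cc1)C(=O)c1ccc(OC)c(OC)c1
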